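The numbers in the tables were computed with made-up constants; the scatter is artificial.

The dusk run loses starting material faster than it gains target: up to the first reading the charge falls at 0.202 h⁻¹, while target grows at 0.0336 h⁻¹.

common to all: starting material 0.10 M
- dusk: reagent 5 equiv; scavenger 1 equiv; temperature 70 °C; the very flask that is asked about, followed so far
- summer: reagent 5 equiv; scavenger 0.67 equiv; temperature 65 °C; run made earlier
- flask: reagent 5.00 equiv; scavenger 1.00 equiv; temperature 70 °C; time 15 h

- dusk (time / h: target / %, starting material / %): 0.833: 2.8, 83.2; 2.50: 10.0, 60.9; 4.00: 15.7, 47.3; 6.00: 19.2, 34.0; 10.0: 21.3, 18.8; 12.0: 20.2, 12.6; 15.0: 17.9, 7.9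
- summer (time / h: target / %, starting material / %): 0.167: 0.1, 96.0; 0.500: 0, 91.2; 0.833: 1.1, 86.1; 1.33: 2.2, 82.1; 2.00: 4.1, 73.8; 2.50: 5.7, 69.9; 3.00: 7.1, 65.9

(each reading ± 0.5 percentage points)

- target taken out counts as made
- additions bring no volume worth counting

- eta: at 15 h raise the temperature by 25 K, then wait 8.0 h
- beta: change nothing and wait 8.0 h more
- theta: at 15 h take out 90% of the target then present, then wait 8.0 h
- zeta: at 15 h add reagent, 50.0% of the amount charged, then wait 8.0 h

- target, in percent of the starting material first charged, at 15 h
- the remedy with the largest gain of target, or "none" below 2 percentage points (eta / beta / theta / zeta / none)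
- target present, with what was taken out counted in, in percent of the starting material first charged, after eta
- target present, with what was taken out counted in, in percent of the starting material first charged, after beta

Reagent stands at 5 equiv, so I treat the fall as pseudo-first-order and integrate it to a fraction left of exp(−kt). The last dusk reading gives k = 0.169 h⁻¹, and the half-life of this line is 4.10 h. In the dusk run target crosses above starting material between 6.00 h and 10.0 h, tops in the readings at 21.3%, and has sunk to 17.9% at 15.0 h, with 7.9% of starting material still there. The unseen share, the charge less both, has reached 74.2%. Target over unseen share gives 0.241 at 15.0 h, and this split is a selectivity factor of my own. Target is the reacted fraction multiplied by the split over the split plus one, so with the split held the curve runs toward that ratio as starting material goes.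

The split in the dusk run fell from 0.301 at 12.0 h. Continuing at that pace, I reckon 0.134 and target 11.6% after beta. At 2.50 h the split reads 0.344 in the dusk run and 0.234 in the cooler summer run, though scavenger differs too. That is a factor of 1.47 for 5 K. Stretched coarsely over 25 K, it gives a split of 1.66 and target near 61.2%, so I choose eta.

The forecast differs from me on heat: it gives 18% now, 12.5% after beta, 4.5% after eta and best none, saying “so target is mostly destroyed”.

The flask gives 18.3% now and 13.9% after beta, and best is eta, at 46.4%, above the forecast and below my figure. The steps are these:

    starting material + released group ⇌ idle adduct, settled at all times (K = 27.0 M⁻¹, ΔH = −8.00 kJ mol⁻¹)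
    intermediate ⇌ target (K = 1.10, k = 0.510 h⁻¹, Ea = 106 kJ mol⁻¹, ΔH = 24.0 kJ mol⁻¹)
    starting material + released group → side product (k = 0.270 M⁻¹ h⁻¹, Ea = 73.0 kJ mol⁻¹)
    starting material + reagent → intermediate + released group (k = 0.390 M⁻¹ h⁻¹, Ea = 73.0 kJ mol⁻¹)
    intermediate ⇌ isomer of the product (K = 9.30, k = 0.270 h⁻¹, Ea = 108 kJ mol⁻¹, ΔH = −86.0 kJ mol⁻¹)
    scavenger + released group → scavenged by-product (k = 180 M⁻¹ h⁻¹, Ea = 78.0 kJ mol⁻¹)
    target → over-reaction product (k = 1.30 × 10⁻⁴ h⁻¹, Ea = 125 kJ mol⁻¹)
    (constants at 70 °C)

In this flask the step from starting material to intermediate has half of its turnover up to 15 h behind it by 3.40 h, and the step from intermediate to isomer of the product reaches that mark of its own turnover later, at 6.82 h. At 15.0 h this flask holds 57.8% of isomer of the product and 15.4% of intermediate, and target over all else that has reacted is a split of 0.249. The repeat at 95 °C holds, at the same time, target 46.1% against 28.5% of isomer of the product and 23.7% of intermediate, a split of 0.855.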